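**Assumption:** Oncostemonol B has no stereocentre and is achiral, so there is no enantiomer to select. The only stereochemical element is the (Z)-C8=C9 alkene (`/C=C\` = cis), and the route controls that.

## Retrosynthetic overview
1. Remove the acetate. The precursor is the C2-symmetric tetraphenol 5, whose four OH groups are equivalent, so only one monoacetate can form.
2. Tetraphenol 5 comes from tetramethyl ether 4 by an alkene-tolerant O-demethylation.
3. Disconnect the central (Z)-C8=C9 bond of 4. It arises by Z-selective homometathesis of two identical Ar-(CH2)7-CH=CH2 units (3).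
4. Disconnect the benzylic C1–C2 bond of 3. It arises by Cu-catalysed coupling of 3,5-dimethoxybenzyl bromide with oct-7-enylmagnesium bromide.
5. No ring is formed in the route, because both arene rings are purchased.

## Route

**Step 1**
Reactants: 1, 8-bromooct-1-ene (1.3 equiv); 2, 3,5-dimethoxybenzyl bromide (1.0 equiv)
Product: 3, 1,3-dimethoxy-5-(non-8-en-1-yl)benzene
Conditions: (i) 1, Mg, cat. I2, THF, rt to 40 °C. (ii) Add this Grignard to 2 with Li2CuCl4 (3 mol %) in THF, −10 °C to rt, 3 h. Quench with aq NH4Cl.
Reagents that add atoms: none (both carbon fragments are numbered reactants)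
Why: This is a Kochi-type Cu-catalysed Grignard/benzylic bromide sp3–sp3 cross-coupling. C1 (benzylic) plus C8 gives the required Ar-(CH2)7-CH=CH2, and the aryl methyl ethers and the remote terminal alkene are inert.

**Step 2**
Reactants: 3 (2 molecules)
Product: 4, (Z)-1,16-bis(3,5-dimethoxyphenyl)hexadec-8-ene (plus ethylene)
Conditions: Grubbs Z-selective cyclometalated (adamantyl-NHC, nitrato) Ru catalyst, 1–2 mol %, THF (about 3 M), 35 °C, static vacuum or Ar sparge to remove ethylene, 8–12 h. Stop at about 85–90 % conversion and quench with ethyl vinyl ether. Polish on AgNO3–silica if needed.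
Reagents that add atoms: none
Why: This is a Z-selective olefin homometathesis. The chelated catalyst forces an all-syn, side-bound metallacyclobutane, which typically gives ≥95:5 Z for unhindered terminal alkenes. Stopping early limits secondary Z-to-E erosion.

**Step 3**
Reactants: 4
Product: 5, (Z)-5,5'-(hexadec-8-ene-1,16-diyl)bis(benzene-1,3-diol)
Conditions: B-iodo-9-BBN (1 M in hexanes, 5 equiv), CH2Cl2, 0 °C to rt, 3–6 h. Concentrate, take up in Et2O, add ethanolamine (5 equiv), filter off the 9-BBN–ethanolamine adduct, then run a short column.
Reagents that add atoms: none (four CH3 groups leave as MeI; H comes from work-up)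
Why: This is a Lewis-acid/iodide SN2 cleavage of aryl methyl ethers. The reagent has no B–H bond and releases no free HX during the reaction, and it haloborates only terminal alkynes. The isolated Z-alkene is therefore neither added to nor isomerised.

**Step 4**
Reactants: 5
Product: 6, Oncostemonol B, 3-[(Z)-16-(3,5-dihydroxyphenyl)hexadec-8-en-1-yl]-5-hydroxyphenyl acetate
Conditions: Ac2O (1.0 equiv, syringe pump over 2 h), Et3N (1.1 equiv), THF (0.02 M), 0 °C. Work up with pH 6 buffer and chromatograph on SiO2. Resubmit recovered 5. Return di- and triacetates to 5 with K2CO3/MeOH.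
Reagents that add atoms: acetic anhydride, CC(=O)OC(C)=O
Why: This is a statistical mono-O-acylation of four symmetry-equivalent phenols, so the monoacetate is a single compound. The theoretical maximum is about 42 % per pass, and I expect about 35–40 % (roughly 55–60 % based on recovered 5). The 4-OH, 3-OH and 2-OH species separate easily, and the alkene is untouched.

## Compound list
| No. | Name | SMILES | Role |
|---|---|---|---|
| 1 | 8-bromooct-1-ene | C=CCCCCCCBr | starting material |
| 2 | 3,5-dimethoxybenzyl bromide | COc1cc(CBr)cc(OC)c1 | starting material |
| 3 | 1,3-dimethoxy-5-(non-8-en-1-yl)benzene | C=CCCCCCCCc1cc(OC)cc(OC)c1 | intermediate |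
| 4 | (Z)-1,16-bis(3,5-dimethoxyphenyl)hexadec-8-ene | COc1cc(CCCCCCC/C=C\CCCCCCCc2cc(OC)cc(OC)c2)cc(OC)c1 | intermediate |
| 5 | (Z)-5,5'-(hexadec-8-ene-1,16-diyl)bis(benzene-1,3-diol) | Oc1cc(O)cc(CCCCCCC/C=C\CCCCCCCc2cc(O)cc(O)c2)c1 | intermediate |
| 6 | Oncostemonol B | CC(=O)Oc1cc(O)cc(CCCCCCC/C=C\CCCCCCCc2cc(O)cc(O)c2)c1 | target |

## Summary
**Total step count:** 4
**Longest linear sequence:** 4

**Steps most likely to fail, with fallbacks**

1. **Step 4: low throughput from statistical monoacetylation, or acetate scrambling.**
   - Fallback: give up late desymmetrisation and join two differentiated halves.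
   - Carry out a Z-selective Wittig reaction (NaHMDS, THF, −78 °C) between {8-[3,5-bis(TBSO)phenyl]octyl}triphenylphosphonium iodide and 8-[3-(PMBO)-5-(TBSO)phenyl]octanal.
   - Remove the PMB group with DDQ, acetylate the single free phenol, then remove the three TBS groups with HF·pyridine.

2. **Step 2: insufficient Z:E ratio or conversion in the homometathesis.**
   - Fallback: set the geometry by alkyne semireduction.
   - Couple 3,5-dimethoxyphenylmagnesium bromide with excess 1,7-dibromoheptane (Li2CuCl4) to give 1-(7-bromoheptyl)-3,5-dimethoxybenzene.
   - Alkylate acetylene twice, first with LiC≡CH·EDA and then with n-BuLi/DMPU and a second equivalent of the bromide. This gives 1,16-diarylhexadec-8-yne.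
   - Reduce with Lindlar catalyst/H2 or P-2 Ni to obtain 4.

3. **Step 3: incomplete fourfold demethylation or damage to the alkene.**
   - Fallback: change the protecting group from the start.
   - Run steps 1–2 with commercial 3,5-bis(benzyloxy)benzyl bromide.
   - Debenzylate with BCl3/pentamethylbenzene in CH2Cl2 at −78 °C. This cleaves aryl benzyl ethers without hydrogenation and is expected to leave the alkene intact.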